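**Plan**

- Locants C1–C7a are those of the indene skeleton of the target and C8 is the carboxyl carbon; they are used for every intermediate.
- Retrosynthesis: cut C1–C2 (ring B, acyl radical onto a C7a ethynyl group), then C6–C7 (ring A), then the C8–O lactone bond, the C4–OH bond, C7a–C7 and C3a–C4.
- Enabling feature: C7 is the α-carbon of the C8 acid and C6–C5=C4 is an allyl unit inside ring A (a γ,δ-unsaturated acid). C6–C7 is therefore a Claisen bond, and ring A unravels to a δ-lactone O–C8(=O)–C7–C7a–C3a–C4 whose C4 carries the C5=C6 dienyl arm.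
- Forward: C1 lactone (dihydropyranone) → C5 lactone → C8 δ-lactone → ring A by [3,3] ring contraction → ring B by 5-exo-dig acyl radical closure.
- Stereochemistry: C3 from an organocatalytic aldol; C3a and C7a from anti Michael addition and anti alkylation on the dihydropyranone; C4 from enolate hydroxylation; C7 and C6 from the boat Claisen shift (C4 configuration, E-C5=C6); C1 by thermodynamic protonation.

Key step: step 14

Remark: the natural configurations at C1 and C3 (each α-substituent trans to the neighbouring ring-fusion bond) are taken to be the thermodynamically preferred ketone epimers, so base equilibration converges on them.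

**Step 1**
Reactants: 1 butanal
Product: 2 (R)-2-(hydroxymethyl)butanal
Conditions: aq. CH2O (37%), (S)-α,α-diphenylprolinol trimethylsilyl ether (10 mol%), pH 7 phosphate buffer, PhMe, rt; organic phase dried and used at once
Reagents that add atoms: formaldehyde, C=O
Why: Enamine-catalysed cross-aldol reaction (organocatalytic α-hydroxymethylation), in which the bulky silyl ether blocks one enamine face so that formaldehyde adds to the other and sets C3.

**Step 2**
Reactants: 2 (R)-2-(hydroxymethyl)butanal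
Product: 4 (S)-5-ethyl-5,6-dihydro-2H-pyran-2-one, via hydroxy Z-enoate 3 (not isolated)
Conditions: (PhO)2P(O)CH2CO2Et, NaI, DBU, THF, −78 → 0 °C; then TsOH·H2O (cat.), CH2Cl2, rt
Reagents that add atoms: ethyl 2-(diphenoxyphosphoryl)acetate, CCOC(=O)CP(=O)(Oc1ccccc1)Oc1ccccc1
Why: Ando-type Z-selective Horner–Wadsworth–Emmons olefination under amine/NaI conditions (no alkoxide, hence no retro-aldol), after which the cis hydroxymethyl group lactonises; C3 is untouched.

**Step 3**
Reactants: 4 (S)-5-ethyl-5,6-dihydro-2H-pyran-2-one, 5 methyl butanoate, 6 tert-butyl(2-iodoethoxy)dimethylsilane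
Product: 9 all-trans C1 lactone methyl 2-[3-(2-silyloxyethyl)-5-ethyl-2-oxooxan-4-yl]butanoate, via lithium enolate of methyl butanoate 7 (not isolated), via lithium enolate of the Michael adduct 8 (not isolated)
Conditions: LiN(i-Pr)2, 5, THF, −78 °C; then 4, −78 °C; then 6, HMPA, −78 → −30 °C
Reagents that add atoms: none
Why: Michael addition–enolate alkylation (three-component coupling): the ester enolate should add to C3a anti to the C3 ethyl group (axial attack on the half-chair) and the resulting lactone enolate should be alkylated at C7a anti to the new C3a branch, giving the 3,4-trans-4,5-trans ring; the ester α-carbon (C4) is left unset and is erased in step 6.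

**Step 4**
Reactants: 9 all-trans C1 lactone
Product: 10 lactol of 9 (anomers)
Conditions: (Me2CHCHMe)2BH (disiamylborane, 3 equiv), THF, 0 °C → rt; then H2O
Reagents that add atoms: none
Why: Chemoselective borane reduction of a lactone, which stops at the hemiacetal and leaves the methyl ester and the silyl ether alone; the anomeric centre is of no consequence.

**Step 5**
Reactants: 10 lactol of 9
Product: 12 4,5-cis C5 lactone 3,5-diethyl-4-(5-silyloxypent-1-yn-3-yl)oxan-2-one, via alkynyl hydroxy ester 11 (not isolated)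
Conditions: MeC(O)C(N2)P(O)(OMe)2, K2CO3, MeOH, 0 °C → rt; then PPTS (cat.), PhMe, 40 °C
Reagents that add atoms: dimethyl (1-diazo-2-oxopropyl)phosphonate, COP(=O)(OC)C(=[N+]=[N-])C(C)=O
Why: Ohira–Bestmann (Seyferth–Gilbert) homologation of the open hydroxy aldehyde turns C1 into the ethynyl group, and the freed C2 hydroxyl lactonises onto the methyl ester so that C4 becomes the α-carbon of a ring carbonyl; C7a should survive because alkyne formation outruns enolisation, and the C3 ethyl and C3a branch are now cis on the new ring.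

**Step 6**
Reactants: 12 4,5-cis C5 lactone
Product: 14 3-hydroxy lactone 3,5-diethyl-3-hydroxy-4-(5-silyloxypent-1-yn-3-yl)oxan-2-one, via potassium lactone enolate 13 (not isolated)
Conditions: KN(SiMe3)2 (1.1 equiv), THF, −78 → −45 °C; then 2-(phenylsulfonyl)-3-phenyloxaziridine, −78 °C; then AcOH
Reagents that add atoms: 2-(phenylsulfonyl)-3-phenyloxaziridine, O=S(=O)(c1ccccc1)N1OC1c1ccccc1
Why: Davis enolate hydroxylation: one equivalent of base should give the lactone enolate (its α-C–H is more acidic than the alkyne C–H), and oxygen is delivered to the face anti to the pseudoaxial C3a branch, which sets C4 with the hydroxyl trans to that branch.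

**Step 7**
Reactants: 14 3-hydroxy lactone
Product: 15 lactol of 14 (oxane-2,3-diol, anomers)
Conditions: i-Bu2AlH (2.5 equiv), CH2Cl2, −78 °C; aq. potassium sodium tartrate
Reagents that add atoms: none
Why: Partial reduction of a lactone with i-Bu2AlH: the tetrahedral aluminate persists at −78 °C and gives the lactol on work-up, the first equivalent of hydride being consumed by the tertiary hydroxyl.

**Step 8**
Reactants: 15 lactol of 14
Product: 16 (2E)-8-silyloxy-2,4-diethyl-6-ethynyl-4-hydroxy-5-(1-hydroxybutan-2-yl)oct-2-enal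
Conditions: Ph3P=C(Et)CHO, PhMe, 90 °C
Reagents that add atoms: 2-(triphenyl-λ5-phosphanylidene)butanal, CCC(C=O)=P(c1ccccc1)(c1ccccc1)c1ccccc1
Why: Wittig olefination of the open hydroxy aldehyde with a formyl-stabilised ylide, E-selective as for stabilised ylides, so the formyl group ends trans and the C6 ethyl cis to C4; ring opening frees the C2 hydroxyl.

**Step 9**
Reactants: 16 enal diol
Product: 17 C2 tert-butyldiphenylsilyl ether of 16
Conditions: t-BuPh2SiCl, imidazole, CH2Cl2, 0 °C
Reagents that add atoms: tert-butyl(chloro)diphenylsilane, CC(C)(C)[Si](Cl)(c1ccccc1)c1ccccc1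
Why: Silyl ether formation, selective for the primary C2 hydroxyl because the tertiary C4 hydroxyl is too hindered to react.

**Step 10**
Reactants: 17 bis-silyl ether
Product: 18 (2E)-5-(1-silyloxybutan-2-yl)-2,4-diethyl-6-ethynyl-4,8-dihydroxyoct-2-enal
Conditions: HF·pyridine, pyridine, THF, 0 °C
Reagents that add atoms: none
Why: Selective fluoride desilylation: a primary tert-butyldimethylsilyl ether is cleaved much faster than a primary tert-butyldiphenylsilyl ether under buffered HF·pyridine.

**Step 11**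
Reactants: 18 enal diol
Product: 20 C8 δ-lactone enal, via lactol 19 (not isolated)
Conditions: TEMPO (20 mol%), PhI(OAc)2 (2.5 equiv), CH2Cl2, rt
Reagents that add atoms: none
Why: Oxoammonium-mediated oxidative lactonisation of a 1,5-diol: the primary C8 alcohol is oxidised to the aldehyde, the tertiary C4 hydroxyl closes the lactol and this is oxidised to the lactone, while the enal and the alkyne are inert.

**Step 12**
Reactants: 20 C8 δ-lactone enal
Product: 21 6-ethyl-6-[(1E,3E)-2-ethyl-4-phenylbuta-1,3-dienyl]-4-ethynyl-5-(1-silyloxybutan-2-yl)oxan-2-one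
Conditions: (EtO)2P(O)CH2Ph, n-BuLi, THF, −78 °C; then 20, −78 → 0 °C
Reagents that add atoms: diethyl benzylphosphonate, CCOP(=O)(Cc1ccccc1)OCC
Why: Horner–Wadsworth–Emmons olefination of the enal, E-selective for the new styryl double bond; the aldehyde is far more electrophilic than the lactone carbonyl.

**Step 13**
Reactants: 21 dienyl lactone
Product: 23 3,6-diethyl dienyl lactone (Claisen precursor), via lithium lactone enolate 22 (not isolated)
Conditions: LiN(i-Pr)2 (1.1 equiv), THF, −78 °C; then EtI, DMPU, −78 → −45 °C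
Reagents that add atoms: iodoethane, CCI
Why: Lactone enolate C-alkylation, run below the temperature at which the enolate would rearrange; the ethyl group should enter mainly anti to the C7a ethynyl group, and the C7 epimer ratio is immaterial because C7 is enolised again in step 14.

**Step 14**
Reactants: 23 3,6-diethyl dienyl lactone
Product: 26 ring A acid with both quaternary centres, via silyl ketene acetal 24 (not isolated), via trimethylsilyl ester 25 (not isolated)
Conditions: LiN(i-Pr)2 (2.5 equiv), Me3SiCl–Et3N (excess, internal quench), THF, −78 °C → rt; then PhMe, 80 °C; then 1 M HCl, THF, 0 °C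
Reagents that add atoms: chlorotrimethylsilane, C[Si](C)(C)Cl
Why: Deprotonation at C7 and at the alkyne C–H with in situ silylation gives cyclic silyl ketene acetal 24, an allyl vinyl ether (C7=C8–O–C4–C5=C6) that should undergo a concerted [3,3] shift in which C6–C7 forms as O–C4 breaks and C4=C5 appears; this is the Ireland–Claisen rearrangement in its lactone ring-contraction form. Ring A (C4–C5–C6–C7–C7a–C3a) closes by contraction of the six-membered lactone onto the two alkene carbons through the boat, bicyclo[2.2.2]octane-like transition state, the only one the lactone ring allows. C7 is controlled by the C4 configuration, because the dienyl arm can only reach the lactone face on which it sits, and C6 by the E geometry of C5=C6: the ethyl group cis to C4 ends on the tether side and hence cis to the C7 ethyl. The step needs enolisation at C7 only (the sole α-hydrogen of the lactone) and a sigmatropic shift that outruns ionisation of the tertiary dienylic C4–O bond, which the neutral silyl ketene acetal and a moderate temperature favour. The linear silylethynyl group at C7a leaves as much room as possible on the flank over which the C6 ethyl swings, and concerted shifts of this kind are known to join two fully substituted carbons.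

**Step 15**
Reactants: 26 ring A acid
Product: 27 allyl ester of 26
Conditions: allyl bromide, Cs2CO3, DMF, rt
Reagents that add atoms: allyl bromide, C=CCBr
Why: Carboxylate O-alkylation (SN2 at the allyl halide), which does not require attack at the very hindered C8 carbonyl.

**Step 16**
Reactants: 27 allyl ester
Product: 28 prop-2-enyl 1,2,4-triethyl-6-ethynyl-5-(1-hydroxybutan-2-yl)-2-[(E)-2-phenylethenyl]cyclohex-3-ene-1-carboxylate
Conditions: Bu4NF, THF, 0 °C → rt
Reagents that add atoms: none
Why: Fluoride desilylation, cleaving both the silyl ether at C2 and the alkynyl C–Si bond while the hindered allyl ester stays.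

**Step 17**
Reactants: 28 hydroxy alkyne
Product: 29 C2 carboxylic acid
Conditions: TEMPO (cat.), PhI(OAc)2 (2.5 equiv), MeCN–H2O, rt
Reagents that add atoms: water, O
Why: Oxoammonium oxidation of a primary alcohol through the aldehyde hydrate to the acid; alkenes, the alkyne and the ester are not touched, and C3 is a centre that is equilibrated later in any case.

**Step 18**
Reactants: 29 C2 carboxylic acid
Product: 30 Se-phenyl selenoester of 29
Conditions: PhSeSePh, Bu3P, CH2Cl2, rt
Reagents that add atoms: diphenyl diselenide, c1ccc(cc1)[Se][Se]c1ccccc1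
Why: Selenoester formation through the acyloxyphosphonium salt (phosphine/diselenide activation), the standard entry to acyl radical precursors.

**Step 19**
Reactants: 30 Se-phenyl selenoester
Product: 31 exocyclic enone (trans-fused hexahydroindenone)
Conditions: Bu3SnH (1.3 equiv, slow addition), AIBN (cat.), PhH, 80 °C, 0.01 M
Reagents that add atoms: none
Why: Acyl radical cyclisation of an acyl selenide: the C2 acyl radical should add 5-exo-dig to C1 of the terminal alkyne and the vinyl radical then takes hydrogen from Bu3SnH; ring B closes trans-fused because C3a and C7a are already fixed, and slow addition keeps direct reduction and alkyne hydrostannation behind cyclisation.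

**Step 20**
Reactants: 31 exocyclic enone
Product: 32 allyl ester of the target
Conditions: [(Ph3P)CuH]6, PhH, H2O (5 equiv), rt; then DBU (0.2 equiv), rt
Reagents that add atoms: none
Why: Copper hydride conjugate reduction with [(Ph3P)CuH]6, which reduces the exocyclic enone and leaves isolated alkenes, the styrene and the ester alone; protonation of the enolate followed by DBU equilibration should give the C1 epimer with methyl trans to C7 (C3 equilibrates to its already correct arrangement).

**Step 21**
Reactants: 32 allyl ester of the target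
Product: 33 target acid
Conditions: Pd(PPh3)4 (5 mol%), morpholine, THF, rt
Reagents that add atoms: none
Why: Tsuji–Trost deallylation: Pd(PPh3)4 ionises the allyl ester to a π-allyl complex that morpholine captures, freeing the hindered acid under neutral conditions that do not disturb the ketone α-centres.

**Compound list**

1 | butanal | CCCC=O | starting material
2 | (R)-2-(hydroxymethyl)butanal | CC[C@H](CO)C=O | intermediate
3 | ethyl (S,Z)-4-(hydroxymethyl)hex-2-enoate | CC[C@H](CO)/C=C\C(=O)OCC | intermediate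
4 | (S)-5-ethyl-5,6-dihydro-2H-pyran-2-one | CC[C@@H]1COC(=O)C=C1 | intermediate
5 | methyl butanoate | CCCC(=O)OC | starting material
6 | tert-butyl(2-iodoethoxy)dimethylsilane | CC(C)(C)[Si](C)(C)OCCI | starting material
7 | lithium enolate of methyl butanoate | [Li+].CCC=C([O-])OC | intermediate
8 | lithium lactone enolate of the Michael adduct (C3a branch trans to C3 ethyl) | CC[C@@H]1COC([O-])=C[C@H]1C(CC)C(=O)OC.[Li+] | intermediate
9 | methyl 2-[(3R,4R,5S)-3-(2-{[tert-butyl(dimethyl)silyl]oxy}ethyl)-5-ethyl-2-oxooxan-4-yl]butanoate; 3,4-trans, 4,5-trans; ester α-carbon (C4) unset | CC[C@@H]1COC(=O)[C@H](CCO[Si](C)(C)C(C)(C)C)[C@H]1C(CC)C(=O)OC | intermediate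
10 | lactol of 9 (2-hydroxyoxane, anomers; ring centres as in 9) | CC[C@@H]1COC(O)[C@H](CCO[Si](C)(C)C(C)(C)C)[C@H]1C(CC)C(=O)OC | intermediate
11 | methyl 6-{[tert-butyl(dimethyl)silyl]oxy}-2-ethyl-4-ethynyl-3-(1-hydroxybutan-2-yl)hexanoate (C3, C3a, C7a as in 9) | CC[C@H](CO)[C@H](C(CC)C(=O)OC)[C@H](C#C)CCO[Si](C)(C)C(C)(C)C | intermediate
12 | 3,5-diethyl-4-(5-{[tert-butyl(dimethyl)silyl]oxy}pent-1-yn-3-yl)oxan-2-one; 4,5-cis; ring C3 (target C4) unset | CC[C@@H]1COC(=O)C(CC)[C@@H]1[C@H](C#C)CCO[Si](C)(C)C(C)(C)C | intermediate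
13 | potassium enolate of 12 | CC[C@@H]1COC([O-])=C(CC)[C@@H]1[C@H](C#C)CCO[Si](C)(C)C(C)(C)C.[K+] | intermediate
14 | 3,5-diethyl-3-hydroxy-4-(5-{[tert-butyl(dimethyl)silyl]oxy}pent-1-yn-3-yl)oxan-2-one; hydroxyl trans to the C4 branch, 4,5-cis | CC[C@@H]1COC(=O)[C@](O)(CC)[C@@H]1[C@H](C#C)CCO[Si](C)(C)C(C)(C)C | intermediate
15 | lactol of 14 (oxane-2,3-diol, anomers) | CC[C@@H]1COC(O)[C@](O)(CC)[C@@H]1[C@H](C#C)CCO[Si](C)(C)C(C)(C)C | intermediate
16 | (2E)-8-{[tert-butyl(dimethyl)silyl]oxy}-2,4-diethyl-6-ethynyl-4-hydroxy-5-(1-hydroxybutan-2-yl)oct-2-enal (stereocentres as in 14) | O=C/C(CC)=C/[C@](O)(CC)[C@@H]([C@H](CC)CO)[C@H](C#C)CCO[Si](C)(C)C(C)(C)C | intermediate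
17 | C2 tert-butyldiphenylsilyl ether of 16 | O=C/C(CC)=C/[C@](O)(CC)[C@@H]([C@H](CC)CO[Si](c1ccccc1)(c1ccccc1)C(C)(C)C)[C@H](C#C)CCO[Si](C)(C)C(C)(C)C | intermediate
18 | (2E)-5-(1-{[tert-butyl(diphenyl)silyl]oxy}butan-2-yl)-2,4-diethyl-6-ethynyl-4,8-dihydroxyoct-2-enal | O=C/C(CC)=C/[C@](O)(CC)[C@@H]([C@H](CC)CO[Si](c1ccccc1)(c1ccccc1)C(C)(C)C)[C@H](C#C)CCO | intermediate
19 | lactol formed from 18 (6-hydroxyoxan-2-yl enal, anomers) | O=C/C(CC)=C/[C@@]1(CC)OC(O)C[C@@H](C#C)[C@@H]1[C@H](CC)CO[Si](c2ccccc2)(c2ccccc2)C(C)(C)C | intermediate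
20 | (2E)-2-ethyl-3-[2-ethyl-4-ethynyl-6-oxo-3-(1-silyloxybutan-2-yl)oxan-2-yl]prop-2-enal; ethynyl trans to the C3a branch, enal arm cis to ethynyl | O=C/C(CC)=C/[C@@]1(CC)OC(=O)C[C@@H](C#C)[C@@H]1[C@H](CC)CO[Si](c2ccccc2)(c2ccccc2)C(C)(C)C | intermediate
21 | 6-ethyl-6-[(1E,3E)-2-ethyl-4-phenylbuta-1,3-dien-1-yl]-4-ethynyl-5-(1-{[tert-butyl(diphenyl)silyl]oxy}butan-2-yl)oxan-2-one (ring centres as in 20) | C1C(=O)O[C@](CC)(/C=C(\CC)/C=C/c2ccccc2)[C@@H]([C@H](CC)CO[Si](c2ccccc2)(c2ccccc2)C(C)(C)C)[C@@H]1C#C | intermediate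
22 | lithium enolate of 21 | C1=C([O-])O[C@](CC)(/C=C(\CC)/C=C/c2ccccc2)[C@@H]([C@H](CC)CO[Si](c2ccccc2)(c2ccccc2)C(C)(C)C)[C@@H]1C#C.[Li+] | intermediate
23 | 3,6-diethyl-6-[(1E,3E)-2-ethyl-4-phenylbuta-1,3-dien-1-yl]-4-ethynyl-5-(1-{[tert-butyl(diphenyl)silyl]oxy}butan-2-yl)oxan-2-one; ethynyl trans to the C3a branch and to the C7 ethyl, dienyl arm cis to ethynyl (major C7 epimer shown) | CC[C@H]1C(=O)O[C@](CC)(/C=C(\CC)/C=C/c2ccccc2)[C@@H]([C@H](CC)CO[Si](c2ccccc2)(c2ccccc2)C(C)(C)C)[C@@H]1C#C | intermediate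
24 | cyclic trimethylsilyl ketene acetal of 23 with C-silylated alkyne | CCC1=C(O[Si](C)(C)C)O[C@](CC)(/C=C(\CC)/C=C/c2ccccc2)[C@@H]([C@H](CC)CO[Si](c2ccccc2)(c2ccccc2)C(C)(C)C)[C@@H]1C#C[Si](C)(C)C | intermediate
25 | trimethylsilyl ester of 26 | CCC1=C[C@@](/C=C/c2ccccc2)(CC)[C@](CC)(C(=O)O[Si](C)(C)C)[C@@H](C#C[Si](C)(C)C)[C@@H]1[C@H](CC)CO[Si](c2ccccc2)(c2ccccc2)C(C)(C)C | intermediate
26 | 1,2,4-triethyl-5-(1-{[tert-butyl(diphenyl)silyl]oxy}butan-2-yl)-2-[(E)-2-phenylethenyl]-6-[(trimethylsilyl)ethynyl]cyclohex-3-ene-1-carboxylic acid; C6 ethyl, C7 ethyl and the alkynyl group on one face, styryl, carboxyl and the C3a side chain on the other | CCC1=C[C@@](/C=C/c2ccccc2)(CC)[C@](CC)(C(=O)O)[C@@H](C#C[Si](C)(C)C)[C@@H]1[C@H](CC)CO[Si](c2ccccc2)(c2ccccc2)C(C)(C)C | intermediate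
27 | prop-2-en-1-yl ester of 26 | CCC1=C[C@@](/C=C/c2ccccc2)(CC)[C@](CC)(C(=O)OCC=C)[C@@H](C#C[Si](C)(C)C)[C@@H]1[C@H](CC)CO[Si](c2ccccc2)(c2ccccc2)C(C)(C)C | intermediate
28 | prop-2-en-1-yl 1,2,4-triethyl-6-ethynyl-5-(1-hydroxybutan-2-yl)-2-[(E)-2-phenylethenyl]cyclohex-3-ene-1-carboxylate (centres as in 26) | CCC1=C[C@@](/C=C/c2ccccc2)(CC)[C@](CC)(C(=O)OCC=C)[C@@H](C#C)[C@@H]1[C@H](CC)CO | intermediate
29 | 2-{2,4,5-triethyl-6-ethynyl-4-[(E)-2-phenylethenyl]-5-[(prop-2-en-1-yloxy)carbonyl]cyclohex-2-en-1-yl}butanoic acid (centres as in 26) | CCC1=C[C@@](/C=C/c2ccccc2)(CC)[C@](CC)(C(=O)OCC=C)[C@@H](C#C)[C@@H]1[C@H](CC)C(=O)O | intermediate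
30 | Se-phenyl selenoester of 29 | CCC1=C[C@@](/C=C/c2ccccc2)(CC)[C@](CC)(C(=O)OCC=C)[C@@H](C#C)[C@@H]1[C@H](CC)C(=O)[Se]c2ccccc2 | intermediate
31 | prop-2-en-1-yl (3S,3aR,6S,7R,7aR)-3,4,6,7-tetraethyl-1-methylidene-2-oxo-6-[(E)-2-phenylethenyl]-2,3,3a,6,7,7a-hexahydro-1H-indene-7-carboxylate | CCC1=C[C@@](/C=C/c2ccccc2)(CC)[C@](CC)(C(=O)OCC=C)[C@@H]2[C@@H]1[C@H](CC)C(=O)C2=C | intermediate
32 | prop-2-en-1-yl (1S,3S,3aR,6S,7R,7aR)-3,4,6,7-tetraethyl-1-methyl-2-oxo-6-[(E)-2-phenylethenyl]-2,3,3a,6,7,7a-hexahydro-1H-indene-7-carboxylate | CCC1=C[C@@](/C=C/c2ccccc2)(CC)[C@](CC)(C(=O)OCC=C)[C@@H]2[C@@H]1[C@H](CC)C(=O)[C@H]2C | intermediate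
33 | (1S,3S,3aR,6S,7R,7aR)-3,4,6,7-tetraethyl-1-methyl-2-oxo-6-[(E)-2-phenylethenyl]-2,3,3a,6,7,7a-hexahydro-1H-indene-7-carboxylic acid | CCC1=C[C@@](/C=C/c2ccccc2)(CC)[C@](CC)(C(=O)O)[C@@H]2[C@@H]1[C@H](CC)C(=O)[C@H]2C | target

**Totals and risks**

Total step count: 21. Longest linear sequence: 21 steps (butanal 1 to target 33; 5 and 6 are purchased).

Step 14. Bond formation between the two fully substituted carbons C6 and C7 may be slow, the C6 ethyl being pressed against the C7a alkynyl group in the boat. The tertiary dienylic C4–O bond of the ketene acetal could then ionise and eliminate to a triene acid instead of rearranging. The fallback sets out from 20 and keeps the ring contraction but removes the doubly allylic character of the C–O bond: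
- The enal is converted with HC(OMe)3 and PPTS in MeOH into the dimethyl acetal F1.
- F1 is ethylated as in step 13 to the 3-ethyl lactone acetal F2.
- F2 is rearranged as in step 14, with hydrolysis of the silyl ester at pH 7, to the ring A acid F3, which carries a dimethoxymethyl group on C6 in place of the styryl unit.
- F3 is esterified with allyl bromide and Cs2CO3 to the allyl ester F4.
- Hydrolysis of the acetal (PPTS, acetone–water) gives the C6 aldehyde F5.
- Horner–Wadsworth–Emmons reaction of F5 with lithiated diethyl benzylphosphonate installs the E styryl group and comes back to the route at 27.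

Step 19. Closure to the trans-fused five-membered ring may be slow enough for the α-branched acyl radical to lose CO, to be reduced to the aldehyde, or for tin radicals to add to the terminal alkyne. The fallback sets out from 28 and uses an anionic radical in place of the acyl radical:
- Dess–Martin oxidation gives the ynal F6.
- SmI2 (HMPA, t-BuOH, THF) effects ketyl–alkyne 5-exo-dig reductive cyclisation to the exocyclic allylic alcohol F7 (both C2 carbinol epimers).
- Dess–Martin oxidation of F7 gives the enone and comes back to the route at 31.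

Step 8. The hindered lactol exposes little open hydroxy aldehyde and the formyl-stabilised ylide is a weak nucleophile, so olefination may stall, and prolonged heating invites oxa-Michael closure of the freed C2 hydroxyl onto the enal. The fallback sets out from 15 and replaces the ylide by a more nucleophilic phosphonate, followed by redox adjustment:
- Horner–Wadsworth–Emmons reaction with triethyl 2-phosphonobutanoate (LiCl, DBU, MeCN) gives the E enoate diol F8.
- Silylation of the primary hydroxyl with t-BuPh2SiCl and imidazole gives F9.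
- Reduction with i-Bu2AlH gives the allylic alcohol F10.
- MnO2 oxidises F10 to the enal and comes back to the route at 17.

**Further compounds**

F1 | step 14 | dimethyl acetal of lactone enal 20 | COC(OC)/C(CC)=C/[C@@]1(CC)OC(=O)C[C@@H](C#C)[C@@H]1[C@H](CC)CO[Si](c2ccccc2)(c2ccccc2)C(C)(C)C
F2 | step 14 | 3-ethyl lactone acetal (C7 ethylated F1) | CC[C@H]1C(=O)O[C@](CC)(/C=C(\CC)/C(OC)OC)[C@@H]([C@H](CC)CO[Si](c2ccccc2)(c2ccccc2)C(C)(C)C)[C@@H]1C#C
F3 | step 14 | ring A acid with a dimethoxymethyl group on C6 | CCC1=C[C@@](C(OC)OC)(CC)[C@](CC)(C(=O)O)[C@@H](C#C[Si](C)(C)C)[C@@H]1[C@H](CC)CO[Si](c2ccccc2)(c2ccccc2)C(C)(C)C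
F4 | step 14 | prop-2-en-1-yl ester of F3 | CCC1=C[C@@](C(OC)OC)(CC)[C@](CC)(C(=O)OCC=C)[C@@H](C#C[Si](C)(C)C)[C@@H]1[C@H](CC)CO[Si](c2ccccc2)(c2ccccc2)C(C)(C)C
F5 | step 14 | C6 aldehyde allyl ester | CCC1=C[C@@](C=O)(CC)[C@](CC)(C(=O)OCC=C)[C@@H](C#C[Si](C)(C)C)[C@@H]1[C@H](CC)CO[Si](c2ccccc2)(c2ccccc2)C(C)(C)C
F6 | step 19 | ynal from alcohol 28 | CCC1=C[C@@](/C=C/c2ccccc2)(CC)[C@](CC)(C(=O)OCC=C)[C@@H](C#C)[C@@H]1[C@H](CC)C=O
F7 | step 19 | exocyclic allylic alcohol (1-methylidene-2-hydroxy hexahydroindene, C2 epimers) | CCC1=C[C@@](/C=C/c2ccccc2)(CC)[C@](CC)(C(=O)OCC=C)[C@@H]2[C@@H]1[C@H](CC)C(O)C2=C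
F8 | step 8 | ethyl (2E)-8-silyloxy-2,4-diethyl-6-ethynyl-4-hydroxy-5-(1-hydroxybutan-2-yl)oct-2-enoate | CCOC(=O)/C(CC)=C/[C@](O)(CC)[C@@H]([C@H](CC)CO)[C@H](C#C)CCO[Si](C)(C)C(C)(C)C
F9 | step 8 | C2 tert-butyldiphenylsilyl ether of F8 | CCOC(=O)/C(CC)=C/[C@](O)(CC)[C@@H]([C@H](CC)CO[Si](c1ccccc1)(c1ccccc1)C(C)(C)C)[C@H](C#C)CCO[Si](C)(C)C(C)(C)C
F10 | step 8 | allylic alcohol from F9 | OC/C(CC)=C/[C@](O)(CC)[C@@H]([C@H](CC)CO[Si](c1ccccc1)(c1ccccc1)C(C)(C)C)[C@H](C#C)CCO[Si](C)(C)C(C)(C)C
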